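The strategy is not to attach coumarin B to the crowded cyclohexene but to grow its benzene ring outward from cyclohexene C6. That ring bears oxygen on C5, C7 and C8a. C8, the atom bonded to cyclohexene C6, lies between two of these oxygens, and a siloxyalkyne plus the vinylketene from a 3-alkoxycyclobutenone deliver exactly this pattern. One thermal operation forms the coumarin bonds C8–C8a, C6–C7 and C4a–C8a and leaves the flanking oxygens differentiated as OH and OTIPS. The precursor is a cis-1,6-dialkynyl-1,4-dimethylcyclohex-4-ene with a TIPS-capped ethynyl on quaternary C1 and a TIPS ynol ether on C6. Both stereocentres come from a ring-contracting Claisen rearrangement that relays the carbinol centre of (R)-linalool.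

Key step: step 12

Remark on numbering: cyclohexene C1 is the quaternary carbon and C6 the aryl-bearing carbon. Coumarin A sits on the Z-alkene and coumarin B on C6. The target is (1R,6R), with the aryl and styryl groups cis.
Remark on supply: cyclobutane-1,3-dione is taken as a catalogue compound (it exists as its enol), and the enantiomeric purity of the route is that of the commercial (R)-linalool.

Step 1
Reactants: 1 (R)-(−)-linalool
Product: 2 (5R)-5-ethenyl-5-methyloxolan-2-ol (lactol; anomer mixture)
Conditions: O3 (1.0 equiv, Sudan Red 7B end point), CH2Cl2/MeOH, −78 °C; then Me2S, −78 °C to rt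
Reagents that add atoms: ozone, [O-][O+]=O
Why: Chemoselective ozonolysis, in which the electron-rich trisubstituted alkene reacts far faster than the vinyl group beside the carbinol, the hydroxy aldehyde closes to the lactol, the tertiary C–O stereocentre is untouched and the new anomeric centre is of no consequence.

Step 2
Reactants: 2 (5R)-5-ethenyl-5-methyloxolan-2-ol
Product: 3 (3R)-3-methylhept-1-ene-3,6-diol (C6 epimers)
Conditions: MeMgBr (3 equiv), THF, 0 °C to rt; aq NH4Cl
Reagents that add atoms: methylmagnesium bromide, C[Mg]Br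
Why: Grignard addition to the open hydroxy-aldehyde form of the lactol, the new carbinol centre being formed without control and removed in step 3.

Step 3
Reactants: 3 (3R)-3-methylhept-1-ene-3,6-diol
Product: 4 (5R)-5-hydroxy-5-methylhept-6-en-2-one
Conditions: Dess–Martin periodinane, CH2Cl2, 0 °C to rt
Reagents that add atoms: none
Why: Dess–Martin oxidation can act only on the secondary alcohol, since the tertiary allylic alcohol has no carbinol hydrogen and, unlike with chromium oxidants, is not transposed.

Step 4
Reactants: 4 (5R)-5-hydroxy-5-methylhept-6-en-2-one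
Product: 5 (3R)-7-methoxy-3,6-dimethylhepta-1,6-dien-3-ol (E/Z mixture)
Conditions: MeOCH2PPh3Cl, KOt-Bu (3 equiv each), THF, 0 °C to rt
Reagents that add atoms: (methoxymethyl)triphenylphosphonium chloride, COC[P+](c1ccccc1)(c1ccccc1)c1ccccc1.[Cl-]
Why: Wittig methoxymethylenation of a methyl ketone, in which excess ylide absorbs the free hydroxyl and both enol ether isomers converge in step 5.

Step 5
Reactants: 5 (3R)-7-methoxy-3,6-dimethylhepta-1,6-dien-3-ol
Product: 6 (6R)-6-ethenyl-2-methoxy-3,6-dimethyloxane (mixture at C2 and C3)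
Conditions: PPTS (5 mol%), CH2Cl2, rt
Reagents that add atoms: none
Why: Acid-catalysed intramolecular acetalisation, in which the enol ether is protonated at its methyl-bearing carbon and the oxocarbenium ion is captured by the tertiary hydroxyl in a six-membered closure; the acid is too weak to ionise the allylic alcohol, and the two new centres are erased in step 7.

Step 6
Reactants: 6 (6R)-6-ethenyl-2-methoxy-3,6-dimethyloxane; 7 methyl acrylate
Product: 8 methyl (E)-3-[(2R)-6-methoxy-2,5-dimethyloxan-2-yl]prop-2-enoate (mixture at C5 and C6 of the oxane)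
Conditions: 7 (5 equiv), second-generation Hoveyda–Grubbs catalyst [RuCl2(H2IMes)(=CH-2-(i-PrO)C6H4)] (5 mol%), toluene, 60 °C, argon sparge
Reagents that add atoms: none
Why: Olefin cross-metathesis between a hindered vinyl group that does not homodimerise and an electron-poor acrylate should give the E-enoate selectively, and it is run on the acetal because the enol ether unveiled in step 7 would tie up ruthenium as a Fischer carbene.

Step 7
Reactants: 8 methyl (E)-3-[(2R)-6-methoxy-2,5-dimethyloxan-2-yl]prop-2-enoate
Product: 9 methyl (E)-3-[(2R)-2,5-dimethyl-3,4-dihydro-2H-pyran-2-yl]prop-2-enoate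
Conditions: TMSOTf, i-Pr2NEt, CH2Cl2, −20 °C to rt; basic alumina filtration
Reagents that add atoms: none
Why: Silyl triflate/amine acetal-to-enol-ether elimination, in which the unhindered exocyclic methoxy group is silylated and leaves, the amine removes the only β-hydrogen, and the enoate disfavours ionisation of the tertiary allylic C–O bond so the stereocentre holds.

Step 8
Reactants: 9 methyl (E)-3-[(2R)-2,5-dimethyl-3,4-dihydro-2H-pyran-2-yl]prop-2-enoate
Product: 10 methyl (1R,6S)-6-formyl-3,6-dimethylcyclohex-2-ene-1-carboxylate (CHO cis to CO2Me)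
Conditions: toluene (0.05 M), BHT, silylated sealed tube, 220 °C
Reagents that add atoms: none
Why: Ring-contracting Claisen rearrangement ([3,3]-sigmatropic), in which the C3–C4 tether enforces a boat-like transition state where the axial alkenyl group on pyran C2 bonds through its ester-bearing carbon to the same face of C5; the R carbinol centre (which becomes sp2 C4 of the cyclohexene) is thereby relayed to quaternary C1, while the E geometry places CO2Me on the outside of the boat and hence cis to the formyl group, fixing C6.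

Step 9
Reactants: 10 methyl (1R,6S)-6-formyl-3,6-dimethylcyclohex-2-ene-1-carboxylate
Product: 11 methyl (1R,6S)-6-ethynyl-3,6-dimethylcyclohex-2-ene-1-carboxylate
Conditions: dimethyl (1-diazo-2-oxopropyl)phosphonate, K2CO3, MeOH, 0 °C to rt
Reagents that add atoms: dimethyl (1-diazo-2-oxopropyl)phosphonate, CC(=O)C(=[N+]=[N-])P(=O)(OC)OC
Why: Ohira–Bestmann variant of the Seyferth–Gilbert homologation, which converts the non-enolisable neopentyl aldehyde through a diazoalkene and hydride shift of the alkylidene carbene into the terminal alkyne, K2CO3 in MeOH being too weak to deprotonate C6–H and degenerate toward the methyl ester.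

Step 10
Reactants: 11 methyl (1R,6S)-6-ethynyl-3,6-dimethylcyclohex-2-ene-1-carboxylate
Product: 14 {[(1S,2R)-1,4-dimethyl-2-{[(triisopropylsilyl)oxy]ethynyl}cyclohex-3-en-1-yl]ethynyl}triisopropylsilane, via dibromomethyl ketone 12 (not isolated), via dilithio ynolate 13 (not isolated)
Conditions: CH2Br2, lithium 2,2,6,6-tetramethylpiperidide (from the amine and n-BuLi), THF, −78 °C; add 11; LiN(SiMe3)2, −78 to −20 °C; n-BuLi, −78 °C to rt; TIPSOTf (3 equiv), −78 to 0 °C
Reagents that add atoms: dibromomethane, BrCBr; triisopropylsilyl trifluoromethanesulfonate, CC(C)[Si](C(C)C)(C(C)C)OS(=O)(=O)C(F)(F)F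
Why: Kowalski ester homologation halted at the ynolate, in which LiCHBr2 adds to the ester and the derived dibromo enolate undergoes Br/Li exchange and a 1,2-shift with C6 migrating with retention; the C1 acetylide made by the same excess of base shares the final quench, and the bulk of TIPSOTf directs the ynolate to O-silylation, so both silyl groups arrive in one operation without a separate alkyne capping that the enolisable ester would not tolerate.

Step 11
Reactants: 15 cyclobutane-1,3-dione
Product: 16 3-methoxycyclobut-2-en-1-one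
Conditions: TMSCHN2 (1.0 equiv), Et2O/MeOH, 0 °C
Reagents that add atoms: trimethylsilyldiazomethane, C[Si](C)(C)C=[N+]=[N-]
Why: The dione exists as a strongly acidic enol (a vinylogous carboxylic acid) that protonates the diazoalkane and is O-methylated by the resulting diazonium ion, as in diazoalkane esterification, faster than any ring expansion of the ketone.

Step 12
Reactants: 14 {[(1S,2R)-1,4-dimethyl-2-{[(triisopropylsilyl)oxy]ethynyl}cyclohex-3-en-1-yl]ethynyl}triisopropylsilane; 16 3-methoxycyclobut-2-en-1-one
Product: 20 2-{(1R,6S)-3,6-dimethyl-6-[(triisopropylsilyl)ethynyl]cyclohex-2-en-1-yl}-5-methoxy-3-(triisopropylsilyloxy)phenol, via methoxyvinylketene 17 (not isolated), via vinylcyclobutenone 18 (not isolated), via dienylketene 19 (not isolated)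
Conditions: 16 (1.5 equiv, in portions), degassed toluene, sealed tube, 110 °C then 135 °C
Reagents that add atoms: none
Why: Heat opens 16 by 4π electrocyclic cleavage of its C1–C4 bond to methoxyvinylketene 17, whose electrophilic carbonyl carbon is attacked by the nucleophilic alkyne carbon of 14 that carries cyclohexene C6, so a [2+2] cycloaddition gives 18 and lays down coumarin bonds C8–C8a and C6–C7. A second 4π opening gives dienylketene 19, and the one ring closed here, the benzene ring of coumarin B, forms by 6π electrocyclisation (C4a–C8a) followed by tautomerisation of the cyclohexadienone to phenol 20. This is the Danheiser benzannulation, and the closest known case is the union of ester-derived secondary-alkyl triisopropylsiloxyalkynes with 3-alkylcyclobutenones to give resorcinol monosilyl ethers. No lasting stereocentre is created (the sp3 carbon of 18 is erased on aromatisation), and C1 and C6 are spectators because the medium is neutral and metal-free. The step needs regioselectivity in the [2+2] event, secured by the oxygen-polarised ynol ether matching the ketene dipole, and chemoselectivity, secured because the silyl-capped alkyne and the trisubstituted alkene are much poorer ketenophiles. The weak point is the vinylogous-ester stabilisation of 16, which raises the temperature of the first ring opening, hence the portionwise addition and stepped heating.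

Step 13
Reactants: 20 2-{(1R,6S)-3,6-dimethyl-6-[(triisopropylsilyl)ethynyl]cyclohex-2-en-1-yl}-5-methoxy-3-(triisopropylsilyloxy)phenol; 21 propiolic acid
Product: 22 2-{(1R,6S)-3,6-dimethyl-6-[(triisopropylsilyl)ethynyl]cyclohex-2-en-1-yl}-5-methoxy-3-(triisopropylsilyloxy)phenyl prop-2-ynoate
Conditions: 21, DCC, DMAP (5 mol%), CH2Cl2, 0 °C
Reagents that add atoms: none
Why: Steglich esterification of the only free hydroxyl, with low temperature and little DMAP to limit conjugate addition to the propiolate.

Step 14
Reactants: 22 aryl prop-2-ynoate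
Product: 23 8-{(1R,6S)-3,6-dimethyl-6-[(triisopropylsilyl)ethynyl]cyclohex-2-en-1-yl}-5-methoxy-7-(triisopropylsilyloxy)-2H-chromen-2-one
Conditions: [Au(NCMe){P(t-Bu)2(2-biphenylyl)}]SbF6 (5 mol%), CH2Cl2, rt
Reagents that add atoms: none
Why: Gold-catalysed intramolecular hydroarylation of an aryl propiolate (6-endo-dig, Friedel–Crafts type), in which the cationic monovalent gold complex activates the unhindered terminal ynoate and the only free ortho carbon, activated by the ortho OMe and para OTIPS groups, attacks the alkyne terminus to form C4–C4a; the bulky silyl cap keeps the other alkyne out of play.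

Step 15
Reactants: 23 silyl-protected coumarin B
Product: 24 8-[(1R,6S)-6-ethynyl-3,6-dimethylcyclohex-2-en-1-yl]-7-hydroxy-5-methoxy-2H-chromen-2-one
Conditions: Bu4NF (2.5 equiv), THF, 0 °C to rt; aq NH4Cl
Reagents that add atoms: none
Why: Fluoride-driven desilylation, in which Si–F bond formation cleaves the aryl silyl ether at once and the alkynylsilane more slowly, and any lactone opened by adventitious hydroxide recloses on the mildly acidic work-up because the cinnamate remains Z.

Step 16
Reactants: 24 8-[(1R,6S)-6-ethynyl-3,6-dimethylcyclohex-2-en-1-yl]-7-hydroxy-5-methoxy-2H-chromen-2-one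
Product: 25 8-[(1R,6S)-6-ethynyl-3,6-dimethylcyclohex-2-en-1-yl]-5,7-dimethoxy-2H-chromen-2-one
Conditions: MeI, K2CO3, acetone, rt
Reagents that add atoms: iodomethane, CI
Why: Williamson O-methylation of an acidic 7-hydroxycoumarin with a carbonate base that leaves the terminal alkyne and the lactone alone.

Step 17
Reactants: 26 5,7-dimethoxycoumarin
Product: 27 8-iodo-5,7-dimethoxy-2H-chromen-2-one
Conditions: NIS, CF3CO2H (cat.), MeCN, rt
Reagents that add atoms: N-iodosuccinimide, O=C1CCC(=O)N1I
Why: Electrophilic aromatic iodination, for which C8 is activated by the ortho 7-OMe, the para 5-OMe and the ring oxygen and is less crowded than C6 between two methoxy groups, so 8-iodination should dominate and any isomer should be removable by crystallisation.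

Step 18
Reactants: 25 8-[(1R,6S)-6-ethynyl-3,6-dimethylcyclohex-2-en-1-yl]-5,7-dimethoxy-2H-chromen-2-one; 27 8-iodo-5,7-dimethoxy-2H-chromen-2-one
Product: 28 8-{[(1S,2R)-2-(5,7-dimethoxy-2-oxo-2H-chromen-8-yl)-1,4-dimethylcyclohex-3-en-1-yl]ethynyl}-5,7-dimethoxy-2H-chromen-2-one
Conditions: PdCl2(PPh3)2 (5 mol%), CuI (10 mol%), Et3N, degassed DMF, 60 °C
Reagents that add atoms: none
Why: Sonogashira coupling of an aryl iodide with a terminal alkyne, whose linear geometry keeps the quaternary carbon away from the hindered aryl–palladium centre, under an amine base that both lactones tolerate.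

Step 19
Reactants: 28 alkyne-linked biscoumarin
Product: 29 8-{(Z)-2-[(1R,2R)-2-(5,7-dimethoxy-2-oxo-2H-chromen-8-yl)-1,4-dimethylcyclohex-3-en-1-yl]ethenyl}-5,7-dimethoxy-2H-chromen-2-one (target)
Conditions: H2 (1 atm), Pd/CaCO3 poisoned with Pb(OAc)2, quinoline, EtOAc, rt
Reagents that add atoms: none
Why: Lindlar semi-hydrogenation delivers both hydrogens to one face of the alkyne and so gives the Z-alkene, whose crowding should stop further uptake, while the trisubstituted alkene and the conjugated pyrone double bonds are not reduced on the poisoned surface.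

Compound list
1 | (R)-(−)-linalool | C=C[C@](C)(O)CCC=C(C)C | starting material
2 | (5R)-5-ethenyl-5-methyloxolan-2-ol | C=C[C@@]1(C)CCC(O)O1 | intermediate
3 | (3R)-3-methylhept-1-ene-3,6-diol | C=C[C@](C)(O)CCC(C)O | intermediate
4 | (5R)-5-hydroxy-5-methylhept-6-en-2-one | C=C[C@](C)(O)CCC(C)=O | intermediate
5 | (3R)-7-methoxy-3,6-dimethylhepta-1,6-dien-3-ol | C=C[C@](C)(O)CCC(C)=COC | intermediate
6 | (6R)-6-ethenyl-2-methoxy-3,6-dimethyloxane | C=C[C@@]1(C)CCC(C)C(OC)O1 | intermediate
7 | methyl acrylate | C=CC(=O)OC | starting material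
8 | methyl (E)-3-[(2R)-6-methoxy-2,5-dimethyloxan-2-yl]prop-2-enoate | COC(=O)/C=C/[C@@]1(C)CCC(C)C(OC)O1 | intermediate
9 | methyl (E)-3-[(2R)-2,5-dimethyl-3,4-dihydro-2H-pyran-2-yl]prop-2-enoate | COC(=O)/C=C/[C@@]1(C)CCC(C)=CO1 | intermediate
10 | methyl (1R,6S)-6-formyl-3,6-dimethylcyclohex-2-ene-1-carboxylate | O=C[C@@]1(C)CCC(C)=C[C@H]1C(=O)OC | intermediate
11 | methyl (1R,6S)-6-ethynyl-3,6-dimethylcyclohex-2-ene-1-carboxylate | C#C[C@@]1(C)CCC(C)=C[C@H]1C(=O)OC | intermediate
12 | 2,2-dibromo-1-[(1R,6S)-6-ethynyl-3,6-dimethylcyclohex-2-en-1-yl]ethan-1-one | C#C[C@@]1(C)CCC(C)=C[C@H]1C(=O)C(Br)Br | intermediate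
13 | dilithium salt: C1 acetylide and C6 ynolate | [Li]C#C[C@@]1(C)CCC(C)=C[C@H]1C#CO[Li] | intermediate
14 | {[(1S,2R)-1,4-dimethyl-2-{[(triisopropylsilyl)oxy]ethynyl}cyclohex-3-en-1-yl]ethynyl}triisopropylsilane | CC(C)[Si](C(C)C)(C(C)C)C#C[C@@]1(C)CCC(C)=C[C@H]1C#CO[Si](C(C)C)(C(C)C)C(C)C | intermediate
15 | cyclobutane-1,3-dione | O=C1CC(=O)C1 | starting material
16 | 3-methoxycyclobut-2-en-1-one | COC1=CC(=O)C1 | intermediate
17 | 3-methoxybuta-1,3-dien-1-one (methoxyvinylketene) | C=C(OC)C=C=O | intermediate
18 | 2-cyclohexenyl-4-(1-methoxyethenyl)-3-(triisopropylsilyloxy)cyclobut-2-en-1-one (C4 epimers) | CC(C)[Si](C(C)C)(C(C)C)C#C[C@@]1(C)CCC(C)=C[C@H]1C2=C(O[Si](C(C)C)(C(C)C)C(C)C)C(C(=C)OC)C2=O | intermediate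
19 | 2-cyclohexenyl-5-methoxy-3-(triisopropylsilyloxy)hexa-1,3,5-trien-1-one (dienylketene, ketene and methoxyvinyl groups cis) | CC(C)[Si](C(C)C)(C(C)C)C#C[C@@]1(C)CCC(C)=C[C@H]1C(=C=O)/C(O[Si](C(C)C)(C(C)C)C(C)C)=C\C(=C)OC | intermediate
20 | 2-{(1R,6S)-3,6-dimethyl-6-[(triisopropylsilyl)ethynyl]cyclohex-2-en-1-yl}-5-methoxy-3-(triisopropylsilyloxy)phenol | CC(C)[Si](C(C)C)(C(C)C)C#C[C@@]1(C)CCC(C)=C[C@H]1c1c(O)cc(OC)cc1O[Si](C(C)C)(C(C)C)C(C)C | intermediate
21 | propiolic acid | C#CC(=O)O | starting material
22 | prop-2-ynoate ester of 20 | CC(C)[Si](C(C)C)(C(C)C)C#C[C@@]1(C)CCC(C)=C[C@H]1c1c(OC(=O)C#C)cc(OC)cc1O[Si](C(C)C)(C(C)C)C(C)C | intermediate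
23 | 8-{(1R,6S)-3,6-dimethyl-6-[(triisopropylsilyl)ethynyl]cyclohex-2-en-1-yl}-5-methoxy-7-(triisopropylsilyloxy)-2H-chromen-2-one | CC(C)[Si](C(C)C)(C(C)C)C#C[C@@]1(C)CCC(C)=C[C@H]1c1c(O[Si](C(C)C)(C(C)C)C(C)C)cc(OC)c2ccc(=O)oc12 | intermediate
24 | 8-[(1R,6S)-6-ethynyl-3,6-dimethylcyclohex-2-en-1-yl]-7-hydroxy-5-methoxy-2H-chromen-2-one | C#C[C@@]1(C)CCC(C)=C[C@H]1c1c(O)cc(OC)c2ccc(=O)oc12 | intermediate
25 | 8-[(1R,6S)-6-ethynyl-3,6-dimethylcyclohex-2-en-1-yl]-5,7-dimethoxy-2H-chromen-2-one | C#C[C@@]1(C)CCC(C)=C[C@H]1c1c(OC)cc(OC)c2ccc(=O)oc12 | intermediate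
26 | 5,7-dimethoxycoumarin | COc1cc(OC)c2ccc(=O)oc2c1 | starting material
27 | 8-iodo-5,7-dimethoxy-2H-chromen-2-one | COc1cc(OC)c2ccc(=O)oc2c1I | intermediate
28 | 8-{[(1S,2R)-2-(5,7-dimethoxy-2-oxo-2H-chromen-8-yl)-1,4-dimethylcyclohex-3-en-1-yl]ethynyl}-5,7-dimethoxy-2H-chromen-2-one | COc1cc(OC)c2ccc(=O)oc2c1C#C[C@@]1(C)CCC(C)=C[C@H]1c1c(OC)cc(OC)c2ccc(=O)oc12 | intermediate
29 | CNP0164660.3, (Z)-alkene, (1R,2R) in the cyclohex-3-en-1-yl numbering | COc1cc(OC)c2ccc(=O)oc2c1/C=C\[C@@]1(C)CCC(C)=C[C@H]1c1c(OC)cc(OC)c2ccc(=O)oc12 | target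

Total step count: 19.
Longest linear sequence: 17 (steps 1–10, 12–16, 18 and 19). Steps 11 and 17 are one-step side branches.

Steps most likely to fail

Step 12. The push–pull stabilisation of 16 may keep the four-membered ring closed until temperatures at which the ketene oligomerises, acylates the phenol as it forms, or outlives the ynol ether.
- The fallback sets out from 14 and returns at 20. It makes ketene 17 at room temperature from an acyclic source instead of from the ring.
- Commercial 3,3-dimethoxybutan-2-one is cracked (cat. TsOH, distillation) to 3-methoxybut-3-en-2-one F1.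
- LiN(SiMe3)2 followed by CF3CO2CH2CF3 (THF, −78 °C) gives 1,1,1-trifluoro-5-methoxyhex-5-ene-2,4-dione F2.
- MsN3, Et3N and water in MeCN give 1-diazo-3-methoxybut-3-en-2-one F3 by detrifluoroacetylative diazo transfer.
- Irradiation of F3 with 14 in CH2Cl2 (quartz, rt) triggers a photochemical Wolff rearrangement to 17, which is trapped as 18. Brief heating in toluene at 110 °C carries 18 through 19 to 20.

Step 10. Addition of LiCHBr2 to an ester carbonyl next to a quaternary carbon may be outrun by deprotonation at the allylic C6–H, with erosion of the C6 configuration or drift of the double bond into conjugation.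
- The fallback sets out from 11 and returns at 12, now as an isolated compound, by building the dibromoketone from the aldehyde oxidation level.
- i-Bu2AlH (toluene, −78 °C) gives (1R,6S)-6-ethynyl-3,6-dimethylcyclohex-2-ene-1-carbaldehyde F4.
- The much more electrophilic aldehyde takes up LiCHBr2 at −90 °C to give 2,2-dibromo-1-[(1R,6S)-6-ethynyl-3,6-dimethylcyclohex-2-en-1-yl]ethan-1-ol F5.
- Dess–Martin oxidation of F5 gives 12. LiN(SiMe3)2, n-BuLi and TIPSOTf, as in step 10, then lead through 13 to 14.

Step 19. The alkyne of 28 is shielded by a quaternary carbon on one side and a 2,6-dioxygenated aryl ring on the other. Adsorption on the poisoned surface may therefore be too slow, inviting forcing conditions, Z-to-E isomerisation or saturation of a pyrone double bond.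
- The fallback sets out from 25 (with 27), bypasses 28 and returns at 29. It fixes the Z geometry before the aryl–alkenyl bond is made.
- Rhodium-catalysed trans-hydroboration of the terminal alkyne through a vinylidene complex ([Rh(cod)Cl]2, P(i-Pr)3, Et3N, pinacolborane, cyclohexane, rt) gives the (Z)-2-[(1R,2R)-2-(5,7-dimethoxy-2-oxo-2H-chromen-8-yl)-1,4-dimethylcyclohex-3-en-1-yl]ethenylboronic acid pinacol ester F6.
- Suzuki–Miyaura coupling of F6 with 27 (Pd(PPh3)4, K3PO4, dioxane/H2O, 60 °C, mildly acidic work-up) proceeds with retention of alkene geometry to 29.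

Further compounds
F1 | step 12 | 3-methoxybut-3-en-2-one | C=C(OC)C(C)=O
F2 | step 12 | 1,1,1-trifluoro-5-methoxyhex-5-ene-2,4-dione | C=C(OC)C(=O)CC(=O)C(F)(F)F
F3 | step 12 | 1-diazo-3-methoxybut-3-en-2-one | C=C(OC)C(=O)C=[N+]=[N-]
F4 | step 10 | (1R,6S)-6-ethynyl-3,6-dimethylcyclohex-2-ene-1-carbaldehyde | C#C[C@@]1(C)CCC(C)=C[C@H]1C=O
F5 | step 10 | 2,2-dibromo-1-[(1R,6S)-6-ethynyl-3,6-dimethylcyclohex-2-en-1-yl]ethan-1-ol (carbinol epimers) | C#C[C@@]1(C)CCC(C)=C[C@H]1C(O)C(Br)Br
F6 | step 19 | (Z)-2-[(1R,2R)-2-(5,7-dimethoxy-2-oxo-2H-chromen-8-yl)-1,4-dimethylcyclohex-3-en-1-yl]ethenylboronic acid pinacol ester | CC1(C)OB(/C=C\[C@@]2(C)CCC(C)=C[C@H]2c2c(OC)cc(OC)c3ccc(=O)oc23)OC1(C)C
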